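**Plan**

- Retrosynthesis: the two C‑prenyl bonds are cut first, C3'–CH2 on ring B and then C3–CH2 on ring A, which returns ring A to an aromatic acetyl‑methyl‑phloroglucinol. Ring B is then opened at C4'–C5' and C6'–C1' (and C3'–C4'), leaving a 3‑siloxycyclobutenone on the bridge carbon and a siloxyalkyne. The four‑membered ring is cut into a ketene and ethoxyacetylene, and the three‑carbon arm is cut from C5 of ring A.
- Feature used: ring B is a benzene ring whose three oxygens (C2', C4', C6') alternate with three carbon substituents, and its C1' hangs on C5 of ring A through one CH2. A 3‑siloxycyclobutenone supplies C4', C3', C2', C1' and a siloxyalkyne supplies C5', C6'.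
- Forward: ring A arene (tribenzyl ether, propanoic acid arm on C5) → cyclobutenone on the arm → ring B by benzannulation → debenzylation → ring A dearomatised by prenylation at C3 → ring B unmasked and prenylated at C3'.
- Stereochemistry: the only stereocenter, C3 of ring A (R), is set in step 12 by the chiral ligand of the Pd2(dba)3·CHCl3‑derived catalyst (catalyst control). It is quaternary, so later steps cannot epimerise it.

Key step: step 10

Assumption: the sense of induction of the chiral ligand in step 12 cannot be predicted with certainty; the enantiomer used is the one that gives (R)‑C3.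

Abbreviations and numbering: ArBn = 3‑acetyl‑2,4,6‑tris(benzyloxy)‑5‑methylphenyl; TIPS = triisopropylsilyl. Ring A: C1 acetyl‑bearing, C3 methyl‑bearing (later quaternary), C5 bridge‑bearing. Ring B: C1' bridge‑bearing, C3' prenyl‑bearing, C5' acetyl‑bearing.

**Route**

Step 1
Reactants: 1 2‑methylbenzene‑1,3,5‑triol
Product: 2 1‑(2,4,6‑trihydroxy‑3‑methylphenyl)ethan‑1‑one
Conditions: Ac2O (1.05 equiv), MeSO3H, 80 °C
Reagents that add atoms: acetic anhydride, CC(=O)OC(C)=O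
Why: Friedel–Crafts acylation of the electron‑rich triol, in which the two hydrogen‑bearing ring carbons are equivalent and the first acetyl group slows a second acylation.

Step 2
Reactants: 2 1‑(2,4,6‑trihydroxy‑3‑methylphenyl)ethan‑1‑one; 3 tert‑butyl acrylate
Product: 4 tert‑butyl 3‑(3‑acetyl‑2,4,6‑trihydroxy‑5‑methylphenyl)propanoate
Conditions: DBU (0.3 equiv), MeCN, 60 °C
Reagents that add atoms: none
Why: Michael addition in which the phloroglucinol monoanion reacts through its only hydrogen‑bearing ring carbon (C5) and re‑aromatises, O‑addition being reversible and the tert‑butyl ester being unable to lactonise onto the flanking phenols.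

Step 3
Reactants: 4 tert‑butyl 3‑(3‑acetyl‑2,4,6‑trihydroxy‑5‑methylphenyl)propanoate
Product: 5 tert‑butyl 3‑(ArBn)propanoate
Conditions: BnBr (3.6 equiv), K2CO3, DMF, 60 °C
Reagents that add atoms: benzyl bromide, BrCc1ccccc1
Why: Williamson ether synthesis in a dipolar aprotic solvent, where the phenoxides of the fully substituted ring alkylate on oxygen and every acidic hydrogen that could trap an acid chloride or a ketene is removed.

Step 4
Reactants: 5 tert‑butyl 3‑(ArBn)propanoate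
Product: 6 3‑(ArBn)propanoic acid
Conditions: CF3CO2H/CH2Cl2 (1:4), 0 °C, short reaction time
Reagents that add atoms: none
Why: Acidolysis of the tert‑butyl ester with loss of isobutene, under conditions dilute and brief enough to leave the aryl benzyl ethers and the aryl ketone intact.

Step 5
Reactants: 6 3‑(ArBn)propanoic acid; 7 ethoxyacetylene
Product: 10 4‑[(ArBn)methyl]‑3‑ethoxycyclobut‑2‑en‑1‑one (racemic), via acid chloride 8 (not isolated), via aldoketene 9 (not isolated)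
Conditions: (COCl)2, DMF (cat.), CH2Cl2, 0 °C → rt, evaporate; then 7 (5 equiv), Et3N (1.5 equiv, slow addition), CH2Cl2/hexane, rt
Reagents that add atoms: none
Why: Dehydrochlorination of the acid chloride gives the monoalkylketene, which should undergo the regioselective ketene–ynol ether [2+2] cycloaddition (ketene carbonyl carbon to the unsubstituted alkyne carbon) faster than it dimerises when the alkyne is in excess; the new ring stereocenter forms as a racemate and is erased in step 6.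

Step 6
Reactants: 10 4‑[(ArBn)methyl]‑3‑ethoxycyclobut‑2‑en‑1‑one
Product: 11 2‑[(ArBn)methyl]‑3‑hydroxycyclobut‑2‑en‑1‑one (enol form of the cyclobutane‑1,3‑dione)
Conditions: 1 M HCl, THF, 0 °C → rt
Reagents that add atoms: water, O
Why: Acid‑catalysed hydrolysis of the strained vinylogous ester (water adds to C3, ethanol leaves) gives the 2‑substituted cyclobutane‑1,3‑dione, which rests as its more substituted enol so that the former stereocenter becomes sp2 and carries the arm.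

Step 7
Reactants: 11 2‑[(ArBn)methyl]‑3‑hydroxycyclobut‑2‑en‑1‑one
Product: 12 2‑[(ArBn)methyl]‑3‑[(triisopropylsilyl)oxy]cyclobut‑2‑en‑1‑one
Conditions: TIPSCl (1.05 equiv), Et3N (1.2 equiv), CH2Cl2, 0 °C
Reagents that add atoms: chlorotriisopropylsilane, CC(C)[Si](Cl)(C(C)C)C(C)C
Why: O‑silylation of the strongly acidic enol (a vinylogous carboxylic acid) through its triethylammonium enolate, the more stable enolate having the arm‑bearing carbon between the two oxygens so that the silyl enol ether keeps the arm on C2 and a CH2 at C4.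

Step 8
Reactants: 13 but‑3‑yn‑2‑one
Product: 14 2‑ethynyl‑2‑methyl‑1,3‑dioxolane
Conditions: HOCH2CH2OH, p‑TsOH (cat.), benzene, reflux (Dean–Stark)
Reagents that add atoms: ethane‑1,2‑diol, OCCO
Why: Acid‑catalysed ketalisation driven by azeotropic removal of water, conjugate addition of the diol not competing under acid.

Step 9
Reactants: 14 2‑ethynyl‑2‑methyl‑1,3‑dioxolane
Product: 17 triisopropyl{[(2‑methyl‑1,3‑dioxolan‑2‑yl)ethynyl]oxy}silane, via lithium acetylide 15 (not isolated), via lithium ynolate 16 (not isolated)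
Conditions: n‑BuLi, THF, −78 °C; t‑BuOOLi (from t‑BuOOH and LiN(SiMe3)2), −78 → 0 °C; i‑Pr3SiOTf, −78 °C → rt
Reagents that add atoms: tert‑butyl hydroperoxide, CC(C)(C)OO; triisopropylsilyl trifluoromethanesulfonate, CC(C)[Si](OS(=O)(=O)C(F)(F)F)(C(C)C)C(C)C
Why: Oxidation of the lithium acetylide by lithium tert‑butyl peroxide (oxygen transfer to the acetylide carbon) gives the ynolate, which the bulky silyl triflate traps on oxygen to give the siloxyalkyne.

Step 10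
Reactants: 12 2‑[(ArBn)methyl]‑3‑[(triisopropylsilyl)oxy]cyclobut‑2‑en‑1‑one; 17 triisopropyl{[(2‑methyl‑1,3‑dioxolan‑2‑yl)ethynyl]oxy}silane
Product: 22 4‑[(ArBn)methyl]‑2‑(2‑methyl‑1,3‑dioxolan‑2‑yl)‑3,5‑bis[(triisopropylsilyl)oxy]phenol, via vinylketene 18 (not isolated), via vinylcyclobutenone 19 (not isolated), via dienylketene 20 (not isolated), via cyclohexadienone 21 (not isolated)
Conditions: 17 (1.5 equiv), toluene (0.2 M), 80 °C, then 110 °C
Reagents that add atoms: none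
Why: On heating, 12 should undergo 4π electrocyclic (conrotatory) cleavage of the C1–C4 bond of the four‑membered ring (the future C4'–C3' bond) to vinylketene 18, whose ketene C=C adds siloxyalkyne 17 in a [2+2] cycloaddition that forms C4'–C5' and C6'–C1' and gives 2‑vinylcyclobutenone 19. A second 4π opening of 19 gives dienylketene 20, and ring B closes by a thermal disrotatory 6π electrocyclisation that re‑forms C3'–C4' (dienone 21), after which tautomerisation of a C3' hydrogen gives phenol 22. The closest known reaction is the Danheiser benzannulation in its siloxyalkyne variant, which turns a cyclobutenone and a silyl ynol ether into a resorcinol monosilyl ether; the 3‑siloxy group of 12 only adds the third oxygen. No stereocenter is formed. The step needs regioselectivity in the ketene–alkyne addition, which the polarisation of the ynol ether secures (its oxygen‑remote carbon, the one bearing the dioxolane, is the nucleophile and bonds to the ketene carbonyl carbon), and it needs the ketenes to be intercepted only by the alkyne, which is secured because neither partner has an O–H group and every ring A oxygen is a benzyl ether or a hindered aryl ketone. C4 of the cyclobutenone is an unsubstituted CH2, so no torquoselectivity issue arises and the hydrogen needed for aromatisation is in place.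

Step 11
Reactants: 22 4‑[(ArBn)methyl]‑2‑(2‑methyl‑1,3‑dioxolan‑2‑yl)‑3,5‑bis[(triisopropylsilyl)oxy]phenol
Product: 23 1‑{2,4,6‑trihydroxy‑3‑[[4‑hydroxy‑3‑(2‑methyl‑1,3‑dioxolan‑2‑yl)‑2,6‑bis(triisopropylsilyloxy)phenyl]methyl]‑5‑methylphenyl}ethan‑1‑one
Conditions: H2 (1 atm), Pd/C (10 %), NaHCO3, EtOAc, rt
Reagents that add atoms: none
Why: Hydrogenolysis of the three aryl benzyl ethers at a stage where no alkene is present, the aryl silyl ethers, the dioxolane and the hindered aryl ketone not being reduced under these buffered conditions.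

Step 12
Reactants: 23 (ring A triphenol, ring B still silylated)
Product: 24 (4R)‑2‑acetyl‑3,5‑dihydroxy‑4‑methyl‑4‑(3‑methylbut‑2‑en‑1‑yl)‑6‑{[4‑hydroxy‑3‑(2‑methyl‑1,3‑dioxolan‑2‑yl)‑2,6‑bis(triisopropylsilyloxy)phenyl]methyl}cyclohexa‑2,5‑dien‑1‑one
Conditions: 3‑methylbut‑2‑enyl methyl carbonate (1.1 equiv), Pd2(dba)3·CHCl3 (2.5 mol %), trans‑N,N'‑bis[2‑(diphenylphosphanyl)benzoyl]cyclohexane‑1,2‑diamine (7.5 mol %, the enantiomer that delivers (R)‑C3), THF, 0 °C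
Reagents that add atoms: 3‑methylbut‑2‑en‑1‑yl methyl carbonate, COC(=O)OCC=C(C)C
Why: Asymmetric Tsuji–Trost allylic alkylation run as an alkylative dearomatisation, in which the ring A acylphloroglucinol (the only acidic, carbon‑nucleophilic ring while ring B is silylated) attacks the unsubstituted terminus of the prenyl electrophile generated by zerovalent palladium through C3, the less hindered of its alkyl‑bearing carbons (C5 carries the bulky diarylmethane arm, C1 the acyl group), O‑prenyl ethers re‑ionise, and the chiral ligand selects the face of C3 and so sets the (R) centre.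

Step 13
Reactants: 24 (ring A dearomatised, ring B silylated)
Product: 26 (4R)‑2‑acetyl‑6‑[(3‑acetyl‑2,4,6‑trihydroxyphenyl)methyl]‑3,5‑dihydroxy‑4‑methyl‑4‑(3‑methylbut‑2‑en‑1‑yl)cyclohexa‑2,5‑dien‑1‑one, via ketal triphenol 25 (not isolated)
Conditions: Bu4NF/AcOH (1:1, 2.5 equiv), THF, 0 °C; then PPTS (cat.), acetone/H2O, rt
Reagents that add atoms: water, O
Why: Buffered fluoride cleaves the two aryl silyl ethers, and the dioxolane, now on a trihydroxyphenyl ring that stabilises the benzylic oxocarbenium ion, hydrolyses with a catalytic weak acid that is no stronger than the ring A enols and leaves the prenyl group and the quaternary C3 untouched.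

Step 14
Reactants: 26 (ring B acetyl triphenol with free C3')
Product: 27 (4R)‑2‑acetyl‑6‑{[3‑acetyl‑2,4,6‑trihydroxy‑5‑(3‑methylbut‑2‑en‑1‑yl)phenyl]methyl}‑3,5‑dihydroxy‑4‑methyl‑4‑(3‑methylbut‑2‑en‑1‑yl)cyclohexa‑2,5‑dien‑1‑one (target)
Conditions: 3‑methylbut‑2‑enyl methyl carbonate (1.05 equiv), Pd(PPh3)4 (5 mol %), THF, 0 °C → rt
Reagents that add atoms: 3‑methylbut‑2‑en‑1‑yl methyl carbonate, COC(=O)OCC=C(C)C
Why: Tsuji–Trost C‑allylation of a phloroglucinol at C3', the only ring carbon in the molecule that still bears hydrogen, so that alkylation there is followed by re‑aromatisation and is irreversible, whereas O‑prenylation is reversible under palladium catalysis and quaternisation at C5 or C1' is sterically retarded; C3 has no acidic hydrogen and keeps its configuration.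

**Compound list**

1 | 2‑methylbenzene‑1,3,5‑triol | Cc1c(O)cc(O)cc1O | starting material
2 | 1‑(2,4,6‑trihydroxy‑3‑methylphenyl)ethan‑1‑one | CC(=O)c1c(O)c(C)c(O)cc1O | intermediate
3 | tert‑butyl acrylate | C=CC(=O)OC(C)(C)C | starting material
4 | tert‑butyl 3‑(3‑acetyl‑2,4,6‑trihydroxy‑5‑methylphenyl)propanoate | CC(=O)c1c(O)c(C)c(O)c(CCC(=O)OC(C)(C)C)c1O | intermediate
5 | tert‑butyl 3‑[3‑acetyl‑2,4,6‑tris(benzyloxy)‑5‑methylphenyl]propanoate | CC(=O)c1c(OCc2ccccc2)c(C)c(OCc2ccccc2)c(CCC(=O)OC(C)(C)C)c1OCc1ccccc1 | intermediate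
6 | 3‑[3‑acetyl‑2,4,6‑tris(benzyloxy)‑5‑methylphenyl]propanoic acid | CC(=O)c1c(OCc2ccccc2)c(C)c(OCc2ccccc2)c(CCC(=O)O)c1OCc1ccccc1 | intermediate
7 | ethoxyacetylene | CCOC#C | starting material
8 | 3‑(ArBn)propanoyl chloride | CC(=O)c1c(OCc2ccccc2)c(C)c(OCc2ccccc2)c(CCC(=O)Cl)c1OCc1ccccc1 | intermediate (not isolated)
9 | 3‑(ArBn)prop‑1‑en‑1‑one (aldoketene) | CC(=O)c1c(OCc2ccccc2)c(C)c(OCc2ccccc2)c(CC=C=O)c1OCc1ccccc1 | intermediate (not isolated)
10 | 4‑[(ArBn)methyl]‑3‑ethoxycyclobut‑2‑en‑1‑one, racemic | CC(=O)c1c(OCc2ccccc2)c(C)c(OCc2ccccc2)c(CC2C(=O)C=C2OCC)c1OCc1ccccc1 | intermediate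
11 | 2‑[(ArBn)methyl]‑3‑hydroxycyclobut‑2‑en‑1‑one | CC(=O)c1c(OCc2ccccc2)c(C)c(OCc2ccccc2)c(CC2=C(O)CC2=O)c1OCc1ccccc1 | intermediate
12 | 2‑[(ArBn)methyl]‑3‑[(triisopropylsilyl)oxy]cyclobut‑2‑en‑1‑one | CC(=O)c1c(OCc2ccccc2)c(C)c(OCc2ccccc2)c(CC2=C(O[Si](C(C)C)(C(C)C)C(C)C)CC2=O)c1OCc1ccccc1 | intermediate (key‑step precursor)
13 | but‑3‑yn‑2‑one | CC(=O)C#C | starting material
14 | 2‑ethynyl‑2‑methyl‑1,3‑dioxolane | CC1(OCCO1)C#C | intermediate
15 | lithium (2‑methyl‑1,3‑dioxolan‑2‑yl)acetylide | [Li]C#CC1(C)OCCO1 | intermediate (not isolated)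
16 | lithium 2‑(2‑methyl‑1,3‑dioxolan‑2‑yl)ethynolate | [Li]OC#CC1(C)OCCO1 | intermediate (not isolated)
17 | triisopropyl{[(2‑methyl‑1,3‑dioxolan‑2‑yl)ethynyl]oxy}silane | CC1(OCCO1)C#CO[Si](C(C)C)(C(C)C)C(C)C | intermediate
18 | 2‑[(ArBn)methyl]‑3‑(triisopropylsilyloxy)buta‑1,3‑dien‑1‑one (vinylketene) | CC(=O)c1c(OCc2ccccc2)c(C)c(OCc2ccccc2)c(CC(=C=O)C(=C)O[Si](C(C)C)(C(C)C)C(C)C)c1OCc1ccccc1 | intermediate (not isolated)
19 | 4‑[(ArBn)methyl]‑2‑(2‑methyl‑1,3‑dioxolan‑2‑yl)‑3‑(triisopropylsilyloxy)‑4‑[1‑(triisopropylsilyloxy)vinyl]cyclobut‑2‑en‑1‑one, racemic | CC(=O)c1c(OCc2ccccc2)c(C)c(OCc2ccccc2)c(CC2(C(=C)O[Si](C(C)C)(C(C)C)C(C)C)C(=O)C(C3(C)OCCO3)=C2O[Si](C(C)C)(C(C)C)C(C)C)c1OCc1ccccc1 | intermediate (not isolated)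
20 | 4‑[(ArBn)methyl]‑2‑(2‑methyl‑1,3‑dioxolan‑2‑yl)‑3,5‑bis(triisopropylsilyloxy)hexa‑1,3,5‑trien‑1‑one, ketene and vinyl groups cis on C3=C4 | CC(=O)c1c(OCc2ccccc2)c(C)c(OCc2ccccc2)c(C/C(=C(\O[Si](C(C)C)(C(C)C)C(C)C)C(=C=O)C2(C)OCCO2)C(=C)O[Si](C(C)C)(C(C)C)C(C)C)c1OCc1ccccc1 | intermediate (not isolated)
21 | 4‑[(ArBn)methyl]‑2‑(2‑methyl‑1,3‑dioxolan‑2‑yl)‑3,5‑bis(triisopropylsilyloxy)cyclohexa‑2,4‑dien‑1‑one | CC(=O)c1c(OCc2ccccc2)c(C)c(OCc2ccccc2)c(CC2=C(O[Si](C(C)C)(C(C)C)C(C)C)CC(=O)C(C3(C)OCCO3)=C2O[Si](C(C)C)(C(C)C)C(C)C)c1OCc1ccccc1 | intermediate (not isolated)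
22 | 4‑[(ArBn)methyl]‑2‑(2‑methyl‑1,3‑dioxolan‑2‑yl)‑3,5‑bis[(triisopropylsilyl)oxy]phenol | CC(=O)c1c(OCc2ccccc2)c(C)c(OCc2ccccc2)c(Cc2c(O[Si](C(C)C)(C(C)C)C(C)C)cc(O)c(C3(C)OCCO3)c2O[Si](C(C)C)(C(C)C)C(C)C)c1OCc1ccccc1 | intermediate (key‑step product)
23 | 1‑{2,4,6‑trihydroxy‑3‑[[4‑hydroxy‑3‑(2‑methyl‑1,3‑dioxolan‑2‑yl)‑2,6‑bis(triisopropylsilyloxy)phenyl]methyl]‑5‑methylphenyl}ethan‑1‑one | CC(=O)c1c(O)c(C)c(O)c(Cc2c(O[Si](C(C)C)(C(C)C)C(C)C)cc(O)c(C3(C)OCCO3)c2O[Si](C(C)C)(C(C)C)C(C)C)c1O | intermediate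
24 | (4R)‑2‑acetyl‑3,5‑dihydroxy‑4‑methyl‑4‑(3‑methylbut‑2‑en‑1‑yl)‑6‑{[4‑hydroxy‑3‑(2‑methyl‑1,3‑dioxolan‑2‑yl)‑2,6‑bis(triisopropylsilyloxy)phenyl]methyl}cyclohexa‑2,5‑dien‑1‑one | CC(=O)C1=C(O)[C@](C)(CC=C(C)C)C(O)=C(Cc2c(O[Si](C(C)C)(C(C)C)C(C)C)cc(O)c(C3(C)OCCO3)c2O[Si](C(C)C)(C(C)C)C(C)C)C1=O | intermediate
25 | (4R)‑2‑acetyl‑3,5‑dihydroxy‑4‑methyl‑4‑(3‑methylbut‑2‑en‑1‑yl)‑6‑{[2,4,6‑trihydroxy‑3‑(2‑methyl‑1,3‑dioxolan‑2‑yl)phenyl]methyl}cyclohexa‑2,5‑dien‑1‑one | CC(=O)C1=C(O)[C@](C)(CC=C(C)C)C(O)=C(Cc2c(O)cc(O)c(C3(C)OCCO3)c2O)C1=O | intermediate (not isolated)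
26 | (4R)‑2‑acetyl‑6‑[(3‑acetyl‑2,4,6‑trihydroxyphenyl)methyl]‑3,5‑dihydroxy‑4‑methyl‑4‑(3‑methylbut‑2‑en‑1‑yl)cyclohexa‑2,5‑dien‑1‑one | CC(=O)C1=C(O)[C@](C)(CC=C(C)C)C(O)=C(Cc2c(O)cc(O)c(C(C)=O)c2O)C1=O | intermediate
27 | (4R)‑2‑acetyl‑6‑{[3‑acetyl‑2,4,6‑trihydroxy‑5‑(3‑methylbut‑2‑en‑1‑yl)phenyl]methyl}‑3,5‑dihydroxy‑4‑methyl‑4‑(3‑methylbut‑2‑en‑1‑yl)cyclohexa‑2,5‑dien‑1‑one | CC(=O)C1=C(O)[C@](C)(CC=C(C)C)C(O)=C(Cc2c(O)c(CC=C(C)C)c(O)c(C(C)=O)c2O)C1=O | target

**Step count**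

Total: 14 steps. Longest linear sequence: 12 steps (steps 1–7 and 10–14); the alkyne branch contributes steps 8 and 9.

**Steps most likely to fail**

Step 10 (benzannulation). The vinylogous silyl ester character of 12 may slow the 4π opening. The ynol ether 17, hindered by its quaternary ketal carbon, may then add too slowly, so that the vinylketene oligomerises or acylates the product phenol. Fallback, from 2 to 27: the methylene bridge would be made by a Mannich–Michael coupling of two complete arenes instead of by annulation. Reaction of 2 with N,N‑dimethylmethyleneiminium iodide would give 1‑{3‑[(dimethylamino)methyl]‑2,4,6‑trihydroxy‑5‑methylphenyl}ethan‑1‑one F1. Heated in dioxane with an excess of commercial 2,4,6‑trihydroxyacetophenone, F1 would lose dimethylamine and alkylate a free ring carbon of the partner, giving 1‑{3‑[(3‑acetyl‑2,4,6‑trihydroxyphenyl)methyl]‑2,4,6‑trihydroxy‑5‑methylphenyl}ethan‑1‑one F2. Prenylation of its single hydrogen‑bearing ring carbon under the conditions of step 14 would give 1‑{3‑[(3‑acetyl‑2,4,6‑trihydroxy‑5‑methylphenyl)methyl]‑2,4,6‑trihydroxy‑5‑(3‑methylbut‑2‑en‑1‑yl)phenyl}ethan‑1‑one F3. The dearomatising prenylation of step 12, directed to the methyl‑bearing carbon as the least hindered alkyl‑bearing ring carbon, would then lead to 27.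

Step 12 (asymmetric dearomatising prenylation). Facial discrimination at C3 may be poor because its two flanks differ only one atom further out, and alkylation at C5 or persistent O‑prenylation may compete. Fallback, from 23 to 24: the same alkylation with the achiral catalyst Pd(PPh3)4 would give the racemic dearomatised trione F4. Classical resolution through the (S)‑1‑phenylethylammonium salt of the (4R) acid F5 (fractional crystallisation, or work‑up of the mother liquor if the other diastereomer separates), followed by acidification, would return 24.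

Step 14 (final prenylation). C–H prenylation of ring B may have to compete with quaternisation or O‑alkylation of the unprotected ring A, and the two enolisable rings may exchange across the methylene bridge. Fallback, from 24 to 27: ring A would be masked before ring B is touched.
- Me3SiCHN2 (2 equiv, MeOH/toluene) would convert the two acidic enols of 24 into (4R)‑2‑acetyl‑3,5‑dimethoxy‑4‑methyl‑4‑(3‑methylbut‑2‑en‑1‑yl)‑6‑{[4‑hydroxy‑3‑(2‑methyl‑1,3‑dioxolan‑2‑yl)‑2,6‑bis(triisopropylsilyloxy)phenyl]methyl}cyclohexa‑2,5‑dien‑1‑one F6. It is drawn as the cross‑conjugated isomer; O‑methyl regioisomers would be equivalent masks.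
- Bu4NF/AcOH and then PPTS would give, through (4R)‑2‑acetyl‑3,5‑dimethoxy‑4‑methyl‑4‑(3‑methylbut‑2‑en‑1‑yl)‑6‑{[2,4,6‑trihydroxy‑3‑(2‑methyl‑1,3‑dioxolan‑2‑yl)phenyl]methyl}cyclohexa‑2,5‑dien‑1‑one F7, the compound (4R)‑2‑acetyl‑6‑[(3‑acetyl‑2,4,6‑trihydroxyphenyl)methyl]‑3,5‑dimethoxy‑4‑methyl‑4‑(3‑methylbut‑2‑en‑1‑yl)cyclohexa‑2,5‑dien‑1‑one F8.
- Prenyl bromide and DBU in THF would alkylate C3' of the only acidic ring, giving (4R)‑2‑acetyl‑6‑{[3‑acetyl‑2,4,6‑trihydroxy‑5‑(3‑methylbut‑2‑en‑1‑yl)phenyl]methyl}‑3,5‑dimethoxy‑4‑methyl‑4‑(3‑methylbut‑2‑en‑1‑yl)cyclohexa‑2,5‑dien‑1‑one F9.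
- Krapcho‑type demethylation with LiCl in DMF at 100 °C would release 27.

**Further compounds**

F1 | step 10 | 1‑{3‑[(dimethylamino)methyl]‑2,4,6‑trihydroxy‑5‑methylphenyl}ethan‑1‑one | CC(=O)c1c(O)c(C)c(O)c(CN(C)C)c1O
F2 | step 10 | 1‑{3‑[(3‑acetyl‑2,4,6‑trihydroxyphenyl)methyl]‑2,4,6‑trihydroxy‑5‑methylphenyl}ethan‑1‑one | CC(=O)c1c(O)c(C)c(O)c(Cc2c(O)cc(O)c(C(C)=O)c2O)c1O
F3 | step 10 | 1‑{3‑[(3‑acetyl‑2,4,6‑trihydroxy‑5‑methylphenyl)methyl]‑2,4,6‑trihydroxy‑5‑(3‑methylbut‑2‑en‑1‑yl)phenyl}ethan‑1‑one | CC(=O)c1c(O)c(C)c(O)c(Cc2c(O)c(CC=C(C)C)c(O)c(C(C)=O)c2O)c1O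
F4 | step 12 | racemic 2‑acetyl‑3,5‑dihydroxy‑4‑methyl‑4‑(3‑methylbut‑2‑en‑1‑yl)‑6‑{[4‑hydroxy‑3‑(2‑methyl‑1,3‑dioxolan‑2‑yl)‑2,6‑bis(triisopropylsilyloxy)phenyl]methyl}cyclohexa‑2,5‑dien‑1‑one | CC(=O)C1=C(O)C(C)(CC=C(C)C)C(O)=C(Cc2c(O[Si](C(C)C)(C(C)C)C(C)C)cc(O)c(C3(C)OCCO3)c2O[Si](C(C)C)(C(C)C)C(C)C)C1=O
F5 | step 12 | (S)‑1‑phenylethylammonium enolate of the (4R) trione 24 | CC(=O)C1=C(O)[C@](C)(CC=C(C)C)C([O-])=C(Cc2c(O[Si](C(C)C)(C(C)C)C(C)C)cc(O)c(C3(C)OCCO3)c2O[Si](C(C)C)(C(C)C)C(C)C)C1=O.C[C@H]([NH3+])c1ccccc1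
F6 | step 14 | (4R)‑2‑acetyl‑3,5‑dimethoxy‑4‑methyl‑4‑(3‑methylbut‑2‑en‑1‑yl)‑6‑{[4‑hydroxy‑3‑(2‑methyl‑1,3‑dioxolan‑2‑yl)‑2,6‑bis(triisopropylsilyloxy)phenyl]methyl}cyclohexa‑2,5‑dien‑1‑one | CC(=O)C1=C(OC)[C@](C)(CC=C(C)C)C(OC)=C(Cc2c(O[Si](C(C)C)(C(C)C)C(C)C)cc(O)c(C3(C)OCCO3)c2O[Si](C(C)C)(C(C)C)C(C)C)C1=O
F7 | step 14 | (4R)‑2‑acetyl‑3,5‑dimethoxy‑4‑methyl‑4‑(3‑methylbut‑2‑en‑1‑yl)‑6‑{[2,4,6‑trihydroxy‑3‑(2‑methyl‑1,3‑dioxolan‑2‑yl)phenyl]methyl}cyclohexa‑2,5‑dien‑1‑one | CC(=O)C1=C(OC)[C@](C)(CC=C(C)C)C(OC)=C(Cc2c(O)cc(O)c(C3(C)OCCO3)c2O)C1=O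
F8 | step 14 | (4R)‑2‑acetyl‑6‑[(3‑acetyl‑2,4,6‑trihydroxyphenyl)methyl]‑3,5‑dimethoxy‑4‑methyl‑4‑(3‑methylbut‑2‑en‑1‑yl)cyclohexa‑2,5‑dien‑1‑one | CC(=O)C1=C(OC)[C@](C)(CC=C(C)C)C(OC)=C(Cc2c(O)cc(O)c(C(C)=O)c2O)C1=O
F9 | step 14 | (4R)‑2‑acetyl‑6‑{[3‑acetyl‑2,4,6‑trihydroxy‑5‑(3‑methylbut‑2‑en‑1‑yl)phenyl]methyl}‑3,5‑dimethoxy‑4‑methyl‑4‑(3‑methylbut‑2‑en‑1‑yl)cyclohexa‑2,5‑dien‑1‑one | CC(=O)C1=C(OC)[C@](C)(CC=C(C)C)C(OC)=C(Cc2c(O)c(CC=C(C)C)c(O)c(C(C)=O)c2O)C1=O
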